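**Plan**

- Cuts: the C3–O ester bond (C3 alcohol plus (Z)-2-(acetoxymethyl)but-2-enoic acid); the isopropenyl C=C back to a tertiary alcohol; the C3–O bond back to C3–H (key step); the O1–C2 bond (phenoxide on an epoxide); the aryl–CH2 bond (Stille coupling); in the acid, the C2–CH2OH bond (alkenylalane plus formaldehyde).
- Feature used: the oxygen on the C2 propan-2-yl carbon is 1,3 to C3 (O–CMe2–C2–C3–H), so a carbamate on it brings its nitrogen to the C3 hydrogen through a seven-membered transition state, and a six-membered ring joining the two oxygens can only be cis-fused to the dihydrofuran ring.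
- Forward order: bromination and prenylation of 2,4-dihydroxyacetophenone at C5, epoxidation, closure of the dihydrofuran ring by 5-exo opening; then the temporary six-membered carbonate ring (key step), its methanolysis, esterification at C3, dehydration, desilylation.
- Stereochemistry: C2 from Shi epoxidation (L-fructose-derived ketone) followed by SN2 inversion; C3 from the cis-only tether to C2; the Z alkene from syn-hydroalumination of ethyl but-2-ynoate.
- Protecting-group logic: from step 6 the phenol is a triisopropylsilyl ether, because a para-phenoxide would expel any C3 oxygen leaving group (carbonate or ester) as a quinone methide and end in the benzofuran; it is freed last under non-basic conditions.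

Key step: step 8

**Route**

Step 1
Reactants: 1 1-(2,4-dihydroxyphenyl)ethanone
Product: 2 1-(5-bromo-2,4-dihydroxyphenyl)ethanone
Conditions: Br2 (1.0 equiv), AcOH, 15–20 °C
Reagents that add atoms: bromine, BrBr
Why: Electrophilic aromatic bromination, in which C5 (para to the chelated 2-hydroxyl, ortho to the 4-hydroxyl) is less hindered than C3 between the two hydroxyls, so one equivalent of bromine should give the 5-bromide.

Step 2
Reactants: 2 1-(5-bromo-2,4-dihydroxyphenyl)ethanone
Product: 3 1-{5-bromo-2,4-bis[(tert-butyldimethylsilyl)oxy]phenyl}ethanone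
Conditions: TBSCl, imidazole, DMF, rt to 40 °C
Reagents that add atoms: tert-butyldimethylsilyl chloride, CC(C)(C)[Si](C)(C)Cl
Why: Silylation of both phenols (the chelated one more slowly) masks them for the coupling and the oxidation, and TBSCl with imidazole does not enolise the methyl ketone.

Step 3
Reactants: 3 1-{5-bromo-2,4-bis[(tert-butyldimethylsilyl)oxy]phenyl}ethanone; 4 tributyl(3-methylbut-2-en-1-yl)stannane
Product: 5 1-{2,4-bis[(tert-butyldimethylsilyl)oxy]-5-(3-methylbut-2-en-1-yl)phenyl}ethanone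
Conditions: Pd(PPh3)4 (5 mol %), DMF, 100 °C
Reagents that add atoms: none
Why: Stille coupling at zerovalent palladium, in which the allylpalladium intermediate reductively eliminates at its unsubstituted terminus to give the linear prenyl arene, under neutral conditions that spare the aryl silyl ethers and the ketone.

Step 4
Reactants: 5 1-{2,4-bis[(tert-butyldimethylsilyl)oxy]-5-(3-methylbut-2-en-1-yl)phenyl}ethanone
Product: 6 1-{2,4-bis[(tert-butyldimethylsilyl)oxy]-5-{[(2S)-3,3-dimethyloxiran-2-yl]methyl}phenyl}ethanone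
Conditions: L-fructose-derived Shi ketone (0.3 equiv), Oxone (2KHSO5·KHSO4·K2SO4), K2CO3, Bu4NHSO4, aq. Na2B4O7/Na2EDTA buffer, MeCN–CH2(OMe)2, 0 °C
Reagents that add atoms: potassium peroxymonosulfate (active salt of Oxone), [K+].[O-]S(=O)(=O)OO
Why: Shi asymmetric epoxidation, in which the dioxirane of the L-fructose-derived ketone attacks the electron-rich trisubstituted alkene through a spiro transition state and should give the (S)-epoxide (mirror image of the (R)-epoxide expected from the D-fructose-derived ketone), while the silyl ethers keep the phenols from oxidation.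

Step 5
Reactants: 6 1-{2,4-bis[(tert-butyldimethylsilyl)oxy]-5-{[(2S)-3,3-dimethyloxiran-2-yl]methyl}phenyl}ethanone
Product: 8 1-[(2R)-6-hydroxy-2-(2-hydroxypropan-2-yl)-2,3-dihydro-1-benzofuran-5-yl]ethanone, via epoxy diphenol 7 (not isolated)
Conditions: Bu4NF, THF, 0 °C to rt; then AcOH
Reagents that add atoms: none
Why: Fluoride removes both silyl groups and the phenoxide para to the acetyl group opens the epoxide at its secondary carbon in a 5-exo-tet SN2 reaction (base favours this over 6-endo attack at the tertiary carbon), so C2 is formed with inversion as (R).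

Step 6
Reactants: 8 1-[(2R)-6-hydroxy-2-(2-hydroxypropan-2-yl)-2,3-dihydro-1-benzofuran-5-yl]ethanone
Product: 9 1-[(2R)-2-(2-hydroxypropan-2-yl)-6-[(triisopropylsilyl)oxy]-2,3-dihydro-1-benzofuran-5-yl]ethanone
Conditions: TIPSCl, imidazole, DMF, rt
Reagents that add atoms: triisopropylsilyl chloride, CC(C)[Si](Cl)(C(C)C)C(C)C
Why: Silylation of the phenol only, the tertiary alcohol being too hindered for TIPSCl and imidazole; the bulky silyl ether is chosen to outlast the carbonate methanolysis of step 9 and to shield C7.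

Step 7
Reactants: 9 1-[(2R)-2-(2-hydroxypropan-2-yl)-6-[(triisopropylsilyl)oxy]-2,3-dihydro-1-benzofuran-5-yl]ethanone; 10 2,2,2-trifluoroethyl isocyanate
Product: 11 2-[(2R)-5-acetyl-6-[(triisopropylsilyl)oxy]-2,3-dihydro-1-benzofuran-2-yl]propan-2-yl N-(2,2,2-trifluoroethyl)carbamate
Conditions: CuCl (cat.), DMF, rt
Reagents that add atoms: none
Why: CuCl-catalysed addition of a hindered tertiary alcohol to an alkyl isocyanate (carbamoylation), which touches no stereocentre.

Step 8
Reactants: 11 2-[(2R)-5-acetyl-6-[(triisopropylsilyl)oxy]-2,3-dihydro-1-benzofuran-2-yl]propan-2-yl N-(2,2,2-trifluoroethyl)carbamate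
Product: 15 cis-fused cyclic carbonate of 1-[(2R,3S)-3-hydroxy-2-(2-hydroxypropan-2-yl)-6-[(triisopropylsilyl)oxy]-2,3-dihydro-1-benzofuran-5-yl]ethanone (O3 and the side-chain oxygen joined through C=O), via N-bromo carbamate 12 (not isolated), via C3 bromide 13 (not isolated), via cyclic iminocarbonate 14 (not isolated)
Conditions: CH3CO2Br (stock solution from AgOAc and Br2), CH2Cl2, 0 °C, dark; CBr4, PhCF3, visible light, rt; Ag2CO3, CH2Cl2, rt; aq. AcOH, rt
Reagents that add atoms: water, O; acetyl hypobromite, CC(=O)OBr (its bromine is present only in 12 and 13)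
Why: CH3CO2Br brominates the carbamate nitrogen (12); light cleaves N–Br and the planar carbamate nitrogen radical takes the C3 hydrogen cis to the side chain through a seven-membered transition state (1,6-hydrogen transfer), after which the benzylic radical picks up bromine from CBr4 or from 12 in a chain to give 13. Ag2CO3 ionises the C3–Br bond and the carbamate carbonyl oxygen closes the six-membered ring by 6-exo-tet attack at C3 (14), and aqueous AcOH hydrolyses the C=N bond to the carbonate 15. The closest known reaction type is the Hofmann–Löffler–Freytag-type synthesis of 1,3-diol carbonates from N-trifluoroethyl carbamates at benzylic and tertiary C–H bonds. The new C3 stereocentre is controlled by the tether: the attacking oxygen is held on the C2 side chain, so whichever bromide epimer ionises, only the cis-fused ring can form, giving (3S) from (2R). Site selectivity is needed between C3–H and the C2–H and methyl hydrogens; it is secured by the 1,6-preference of the planar carbamate radical and by C3 being the only benzylic carbon. Ring bromination at C7 and loss of HBr to the benzofuran are held back by the acetyl group para to the ring oxygen, by the bulky silyl ether next to C7 and by the fast intramolecular capture of the benzylic cation.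

Step 9
Reactants: 15 cis-fused cyclic carbonate (see step 8)
Product: 16 1-[(2R,3S)-3-hydroxy-2-(2-hydroxypropan-2-yl)-6-[(triisopropylsilyl)oxy]-2,3-dihydro-1-benzofuran-5-yl]ethanone
Conditions: K2CO3 (cat.), MeOH, 0 °C to rt
Reagents that add atoms: none
Why: Base-catalysed transesterification of the cyclic carbonate by acyl–oxygen cleavage leaves both stereocentres untouched, and because the phenol stays silylated no para-phenoxide is present that could expel the C3 oxygen as a quinone methide.

Step 10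
Reactants: 17 ethyl but-2-ynoate
Product: 19 ethyl (2Z)-2-(hydroxymethyl)but-2-enoate, via alkenylalane 18 (not isolated)
Conditions: i-Bu2AlH, N-methylmorpholine N-oxide, THF, 0 °C; CH2O (gas), −20 °C to rt; aq. work-up
Reagents that add atoms: formaldehyde, C=O; diisobutylaluminium hydride, CC(C)C[AlH]CC(C)C (its aluminium is present only in 18)
Why: syn-Hydroalumination of the ynoate by the amine oxide complex of i-Bu2AlH puts hydrogen on C3 and aluminium on C2 on the same side, and the alkenylalane (or its allenolate form, attacked anti to the methyl group) adds to formaldehyde (vinylalumination, a reductive aldol) so that the hydroxymethyl group ends cis to hydrogen, giving the Z ester.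

Step 11
Reactants: 19 ethyl (2Z)-2-(hydroxymethyl)but-2-enoate
Product: 20 (2Z)-2-(hydroxymethyl)but-2-enoic acid
Conditions: LiOH, THF–H2O, 0 °C to rt; then 1 M HCl
Reagents that add atoms: lithium hydroxide, [Li+].[OH-]
Why: Saponification at or below room temperature, under which angelate-type acids keep their geometry, is placed before acetylation so that the acetate never meets hydroxide.

Step 12
Reactants: 20 (2Z)-2-(hydroxymethyl)but-2-enoic acid
Product: 21 (2Z)-2-(acetoxymethyl)but-2-enoic acid
Conditions: Ac2O, pyridine, CH2Cl2, 0 °C to rt; H2O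
Reagents that add atoms: acetic anhydride, CC(=O)OC(C)=O
Why: O-Acetylation of the primary allylic alcohol, with any anhydride formed at the carboxyl group hydrolysed on aqueous work-up and pyridine too weak a nucleophile to trigger SN2′ exchange of the allylic acetate at 0 °C.

Step 13
Reactants: 16 1-[(2R,3S)-3-hydroxy-2-(2-hydroxypropan-2-yl)-6-[(triisopropylsilyl)oxy]-2,3-dihydro-1-benzofuran-5-yl]ethanone; 21 (2Z)-2-(acetoxymethyl)but-2-enoic acid
Product: 23 (2R,3S)-5-acetyl-2-(2-hydroxypropan-2-yl)-6-[(triisopropylsilyl)oxy]-2,3-dihydro-1-benzofuran-3-yl (2Z)-2-(acetoxymethyl)but-2-enoate, via mixed anhydride 22 (not isolated)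
Conditions: 2,4,6-trichlorobenzoyl chloride, Et3N, toluene, rt; then 16, 80 °C
Reagents that add atoms: 2,4,6-trichlorobenzoyl chloride, O=C(Cl)c1c(Cl)cc(Cl)cc1Cl (its aroyl group is present only in 22)
Why: Yamaguchi esterification run without DMAP (the variant used for angelate esters), in which the secondary C3 hydroxyl attacks the less hindered carbonyl of 22 in preference to the tertiary hydroxyl; the absence of a nucleophilic catalyst avoids Z-to-E isomerisation and SN2′ scrambling, and the C3–O bond is not broken, so the cis configuration is kept.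

Step 14
Reactants: 23 (2R,3S)-5-acetyl-2-(2-hydroxypropan-2-yl)-6-[(triisopropylsilyl)oxy]-2,3-dihydro-1-benzofuran-3-yl (2Z)-2-(acetoxymethyl)but-2-enoate
Product: 25 (2S,3S)-5-acetyl-2-(prop-1-en-2-yl)-6-[(triisopropylsilyl)oxy]-2,3-dihydro-1-benzofuran-3-yl (2Z)-2-(acetoxymethyl)but-2-enoate, via tertiary sulfamate 24 (not isolated)
Conditions: Burgess reagent, toluene, 50 °C
Reagents that add atoms: methyl N-(triethylammoniosulfonyl)carbamate (Burgess reagent), CC[N+](CC)(CC)S(=O)(=O)[N-]C(=O)OC (present only in 24)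
Why: Burgess dehydration, in which the tertiary sulfamate undergoes syn-elimination through a cyclic transition state and one of the six methyl hydrogens is taken in preference to the hindered C2–H, as in the dehydration of related 2-(2-hydroxypropan-2-yl)dihydrobenzofurans to isopropenyl compounds; the descriptor at C2 changes to (S) only because the priorities change.

Step 15
Reactants: 25 (2S,3S)-5-acetyl-2-(prop-1-en-2-yl)-6-[(triisopropylsilyl)oxy]-2,3-dihydro-1-benzofuran-3-yl (2Z)-2-(acetoxymethyl)but-2-enoate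
Product: 26 (2S,3S)-5-acetyl-6-hydroxy-2-(prop-1-en-2-yl)-2,3-dihydro-1-benzofuran-3-yl (2Z)-2-(acetoxymethyl)but-2-enoate
Conditions: HF·pyridine, pyridine, THF, 0 °C to rt
Reagents that add atoms: none
Why: Fluoride cleavage of the aryl silyl ether under buffered, non-basic conditions frees the chelated phenol without forming the phenoxide, so the C3 ester, the allylic acetate and the alkene geometry are kept.

**Compound list**

1 | 1-(2,4-dihydroxyphenyl)ethanone | CC(=O)c1ccc(O)cc1O | starting material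
2 | 1-(5-bromo-2,4-dihydroxyphenyl)ethanone | CC(=O)c1cc(Br)c(O)cc1O | intermediate
3 | 1-{5-bromo-2,4-bis[(tert-butyldimethylsilyl)oxy]phenyl}ethanone | CC(=O)c1cc(Br)c(O[Si](C)(C)C(C)(C)C)cc1O[Si](C)(C)C(C)(C)C | intermediate
4 | tributyl(3-methylbut-2-en-1-yl)stannane | CCCC[Sn](CCCC)(CCCC)CC=C(C)C | starting material
5 | 1-{2,4-bis[(tert-butyldimethylsilyl)oxy]-5-(3-methylbut-2-en-1-yl)phenyl}ethanone | CC(=O)c1cc(CC=C(C)C)c(O[Si](C)(C)C(C)(C)C)cc1O[Si](C)(C)C(C)(C)C | intermediate
6 | 1-{2,4-bis[(tert-butyldimethylsilyl)oxy]-5-{[(2S)-3,3-dimethyloxiran-2-yl]methyl}phenyl}ethanone | CC(=O)c1cc(C[C@@H]2OC2(C)C)c(O[Si](C)(C)C(C)(C)C)cc1O[Si](C)(C)C(C)(C)C | intermediate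
7 | 1-{5-{[(2S)-3,3-dimethyloxiran-2-yl]methyl}-2,4-dihydroxyphenyl}ethanone (not isolated; present as its tetrabutylammonium phenoxide) | CC(=O)c1cc(C[C@@H]2OC2(C)C)c(O)cc1O | intermediate
8 | 1-[(2R)-6-hydroxy-2-(2-hydroxypropan-2-yl)-2,3-dihydro-1-benzofuran-5-yl]ethanone | CC(C)(O)[C@@H]1Oc2cc(O)c(C(C)=O)cc2C1 | intermediate
9 | 1-[(2R)-2-(2-hydroxypropan-2-yl)-6-[(triisopropylsilyl)oxy]-2,3-dihydro-1-benzofuran-5-yl]ethanone | CC(C)(O)[C@@H]1Oc2cc(O[Si](C(C)C)(C(C)C)C(C)C)c(C(C)=O)cc2C1 | intermediate
10 | 2,2,2-trifluoroethyl isocyanate | O=C=NCC(F)(F)F | starting material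
11 | 2-[(2R)-5-acetyl-6-[(triisopropylsilyl)oxy]-2,3-dihydro-1-benzofuran-2-yl]propan-2-yl N-(2,2,2-trifluoroethyl)carbamate | CC(C)(OC(=O)NCC(F)(F)F)[C@@H]1Oc2cc(O[Si](C(C)C)(C(C)C)C(C)C)c(C(C)=O)cc2C1 | intermediate
12 | N-bromo derivative of 11 (not isolated) | CC(C)(OC(=O)N(Br)CC(F)(F)F)[C@@H]1Oc2cc(O[Si](C(C)C)(C(C)C)C(C)C)c(C(C)=O)cc2C1 | intermediate
13 | 3-bromo derivative of 11, either C3 epimer, C2 as in 11 (not isolated) | CC(C)(OC(=O)NCC(F)(F)F)[C@@H]1Oc2cc(O[Si](C(C)C)(C(C)C)C(C)C)c(C(C)=O)cc2C1Br | intermediate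
14 | cis-fused cyclic N-(2,2,2-trifluoroethyl)iminocarbonate of diol 16 (not isolated) | CC1(C)OC(=NCC(F)(F)F)O[C@H]2c3cc(C(C)=O)c(O[Si](C(C)C)(C(C)C)C(C)C)cc3O[C@@H]12 | intermediate
15 | cis-fused cyclic carbonate of diol 16, (2R,3S) in benzofuran numbering | CC1(C)OC(=O)O[C@H]2c3cc(C(C)=O)c(O[Si](C(C)C)(C(C)C)C(C)C)cc3O[C@@H]12 | intermediate
16 | 1-[(2R,3S)-3-hydroxy-2-(2-hydroxypropan-2-yl)-6-[(triisopropylsilyl)oxy]-2,3-dihydro-1-benzofuran-5-yl]ethanone | CC(C)(O)[C@@H]1Oc2cc(O[Si](C(C)C)(C(C)C)C(C)C)c(C(C)=O)cc2[C@@H]1O | intermediate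
17 | ethyl but-2-ynoate | CC#CC(=O)OCC | starting material
18 | ethyl (2E)-2-(diisobutylalumanyl)but-2-enoate (not isolated) | C/C=C(\C(=O)OCC)[Al](CC(C)C)CC(C)C | intermediate
19 | ethyl (2Z)-2-(hydroxymethyl)but-2-enoate | C/C=C(\C(=O)OCC)CO | intermediate
20 | (2Z)-2-(hydroxymethyl)but-2-enoic acid | C/C=C(\C(=O)O)CO | intermediate
21 | (2Z)-2-(acetoxymethyl)but-2-enoic acid | C/C=C(\C(=O)O)COC(C)=O | intermediate
22 | (2Z)-2-(acetoxymethyl)but-2-enoic 2,4,6-trichlorobenzoic anhydride (not isolated) | C/C=C(\C(=O)OC(=O)c1c(Cl)cc(Cl)cc1Cl)COC(C)=O | intermediate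
23 | (2R,3S)-5-acetyl-2-(2-hydroxypropan-2-yl)-6-[(triisopropylsilyl)oxy]-2,3-dihydro-1-benzofuran-3-yl (2Z)-2-(acetoxymethyl)but-2-enoate | CC(C)(O)[C@@H]1Oc2cc(O[Si](C(C)C)(C(C)C)C(C)C)c(C(C)=O)cc2[C@@H]1OC(=O)/C(=C\C)COC(C)=O | intermediate
24 | triethylammonium salt of the N-(methoxycarbonyl)sulfamate ester of the tertiary alcohol of 23 (not isolated) | COC(=O)[N-]S(=O)(=O)OC(C)(C)[C@@H]1Oc2cc(O[Si](C(C)C)(C(C)C)C(C)C)c(C(C)=O)cc2[C@@H]1OC(=O)/C(=C\C)COC(C)=O.CC[NH+](CC)CC | intermediate
25 | (2S,3S)-5-acetyl-2-(prop-1-en-2-yl)-6-[(triisopropylsilyl)oxy]-2,3-dihydro-1-benzofuran-3-yl (2Z)-2-(acetoxymethyl)but-2-enoate | C=C(C)[C@@H]1Oc2cc(O[Si](C(C)C)(C(C)C)C(C)C)c(C(C)=O)cc2[C@@H]1OC(=O)/C(=C\C)COC(C)=O | intermediate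
26 | (2S,3S)-5-acetyl-6-hydroxy-2-(prop-1-en-2-yl)-2,3-dihydro-1-benzofuran-3-yl (2Z)-2-(acetoxymethyl)but-2-enoate | C=C(C)[C@@H]1Oc2cc(O)c(C(C)=O)cc2[C@@H]1OC(=O)/C(=C\C)COC(C)=O | target

**Step count and risks**

Total: 15 steps. Longest linear sequence: 12 steps (steps 1–9 and 13–15); the acid 21 is made in 3 steps (10–12).

Steps most likely to fail:

1. Step 8. The directed stage may not compete: CH3CO2Br may brominate the arene at C7 instead of the carbamate nitrogen, or the nitrogen radical may return to N–H without abstracting at C3. Fallback: it sets out from 9. Boc2O and DMAP (cat.) in MeCN should give the tert-butyl carbonate F1. Wohl–Ziegler bromination (NBS, AIBN, PhCF3, 80 °C) at the only benzylic carbon gives the C3 bromide F2. AgOTf and 2,6-di-tert-butylpyridine in CH2Cl2 at −20 °C ionise the bromide, the carbonate carbonyl oxygen closes the same cis-only six-membered ring and isobutene is lost. The route is rejoined at 15.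

2. Step 13. Acylation of the hindered cis alcohol may be slow, and during it the activated acid may isomerise from Z to E (γ-deprotonation or reversible conjugate addition) or exchange its allylic acetate by SN2′ attack. Fallback: it sets out from 16. But-2-ynoic acid, DCC and DMAP (cat.) in CH2Cl2 give the but-2-ynoate F3, an unhindered acyl group with no alkene geometry to lose. syn-Hydrostannation (Bu3SnH, Pd(PPh3)4, THF) places tin on C2 of the acyl group and gives the (E)-2-stannyl enoate F4. I2 in CH2Cl2 gives with retention the (E)-2-iodo enoate F5. Stille coupling with (tributylstannyl)methanol (Pd(PPh3)4, dioxane, 80 °C) gives the (Z)-2-(hydroxymethyl) enoate F6. Ac2O and pyridine acetylate the primary hydroxyl only, and the route is rejoined at 23.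

3. Step 14. The tertiary sulfamate may ionise with participation of the neighbouring cis ester carbonyl (acyl transfer to the tertiary oxygen) instead of undergoing syn-elimination toward a methyl group. Fallback: it sets out from 16. TESCl and imidazole silylate the secondary hydroxyl and give the triethylsilyl ether F7. SOCl2 and pyridine at 0 °C dehydrate the tertiary alcohol, with no ester nearby, to the isopropenyl compound F8. AcOH–THF–H2O removes the triethylsilyl group and gives the C3 alcohol F9. Yamaguchi esterification with 21 through 22, as in step 13, rejoins the route at 25.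

**Further compounds**

F1 | step 8 | tert-butyl 2-[(2R)-5-acetyl-6-[(triisopropylsilyl)oxy]-2,3-dihydro-1-benzofuran-2-yl]propan-2-yl carbonate | CC(C)(OC(=O)OC(C)(C)C)[C@@H]1Oc2cc(O[Si](C(C)C)(C(C)C)C(C)C)c(C(C)=O)cc2C1
F2 | step 8 | 3-bromo derivative of F1, either C3 epimer | CC(C)(OC(=O)OC(C)(C)C)[C@@H]1Oc2cc(O[Si](C(C)C)(C(C)C)C(C)C)c(C(C)=O)cc2C1Br
F3 | step 13 | (2R,3S)-5-acetyl-2-(2-hydroxypropan-2-yl)-6-[(triisopropylsilyl)oxy]-2,3-dihydro-1-benzofuran-3-yl but-2-ynoate | CC(C)(O)[C@@H]1Oc2cc(O[Si](C(C)C)(C(C)C)C(C)C)c(C(C)=O)cc2[C@@H]1OC(=O)C#CC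
F4 | step 13 | (2R,3S)-5-acetyl-2-(2-hydroxypropan-2-yl)-6-[(triisopropylsilyl)oxy]-2,3-dihydro-1-benzofuran-3-yl (2E)-2-(tributylstannyl)but-2-enoate | CC(C)(O)[C@@H]1Oc2cc(O[Si](C(C)C)(C(C)C)C(C)C)c(C(C)=O)cc2[C@@H]1OC(=O)/C(=C\C)[Sn](CCCC)(CCCC)CCCC
F5 | step 13 | (2R,3S)-5-acetyl-2-(2-hydroxypropan-2-yl)-6-[(triisopropylsilyl)oxy]-2,3-dihydro-1-benzofuran-3-yl (2E)-2-iodobut-2-enoate | CC(C)(O)[C@@H]1Oc2cc(O[Si](C(C)C)(C(C)C)C(C)C)c(C(C)=O)cc2[C@@H]1OC(=O)/C(I)=C\C
F6 | step 13 | (2R,3S)-5-acetyl-2-(2-hydroxypropan-2-yl)-6-[(triisopropylsilyl)oxy]-2,3-dihydro-1-benzofuran-3-yl (2Z)-2-(hydroxymethyl)but-2-enoate | CC(C)(O)[C@@H]1Oc2cc(O[Si](C(C)C)(C(C)C)C(C)C)c(C(C)=O)cc2[C@@H]1OC(=O)/C(=C\C)CO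
F7 | step 14 | 1-[(2R,3S)-2-(2-hydroxypropan-2-yl)-3-[(triethylsilyl)oxy]-6-[(triisopropylsilyl)oxy]-2,3-dihydro-1-benzofuran-5-yl]ethanone | CC(C)(O)[C@@H]1Oc2cc(O[Si](C(C)C)(C(C)C)C(C)C)c(C(C)=O)cc2[C@@H]1O[Si](CC)(CC)CC
F8 | step 14 | 1-[(2S,3S)-2-(prop-1-en-2-yl)-3-[(triethylsilyl)oxy]-6-[(triisopropylsilyl)oxy]-2,3-dihydro-1-benzofuran-5-yl]ethanone | C=C(C)[C@@H]1Oc2cc(O[Si](C(C)C)(C(C)C)C(C)C)c(C(C)=O)cc2[C@@H]1O[Si](CC)(CC)CC
F9 | step 14 | 1-[(2S,3S)-3-hydroxy-2-(prop-1-en-2-yl)-6-[(triisopropylsilyl)oxy]-2,3-dihydro-1-benzofuran-5-yl]ethanone | C=C(C)[C@@H]1Oc2cc(O[Si](C(C)C)(C(C)C)C(C)C)c(C(C)=O)cc2[C@@H]1O
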